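**Retrosynthetic overview**

- Target ring numbering: C1 henicosyl, C2 OH, C3 C=O, C4 methyl, C5 OH, C6 C=O. The strategy rests on this single, fully substituted carbocycle, with chain and methyl para and an oxygen on each of the other four carbons.
- Last operations: hydrolysis of a quinone carrying C2–OMe and C5–OEt, preceded by oxidation of the matching hydroquinone.
- Ring formation (the only ring): the C5–C6 bond is made by 6π closure of a dienylketene, which arises by 4π opening of a cyclobutenone. In that cyclobutenone C6, C1, C2 and C3 are the four ring carbons and C4–C5 is a (Z)-1-ethoxyprop-1-en-2-yl group on C3.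
- The cyclobutenone is joined at C3–C4 by adding a β-ethoxyvinyllithium (from ethyl prop-1-enyl ether) to 3-henicosyl-4-methoxycyclobutenedione, itself made from dimethyl squarate and henicosylmagnesium bromide (chain from docosanoic acid).

Key step: step 6

Assumption: the amine-promoted dehydrobromination in step 4 is taken to give mainly the Z bromo enol ether (bromine cis to ethoxy), as the lower homologue 2-ethoxyvinyl bromide does; any E isomer is removed by fractional distillation before lithiation.

**Route**

Step 1
Reactants: 1 docosanoic acid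
Product: 3 1-bromohenicosane, via docosanoyl hypobromite 2 (not isolated)
Conditions: Br2, HgO, CCl4, reflux, dark
Reagents that add atoms: bromine, BrBr
Why: Cristol–Firth variant of the Hunsdiecker reaction, in which the acyl hypobromite formed on HgO undergoes homolysis and decarboxylation and the primary henicosyl radical abstracts bromine, a sequence that is dependable for long saturated fatty acids.

Step 2
Reactants: 3 1-bromohenicosane; 4 dimethyl squarate (3,4-dimethoxycyclobut-3-ene-1,2-dione)
Product: 6 racemic 4-henicosyl-4-hydroxy-2,3-dimethoxycyclobut-2-en-1-one, via henicosylmagnesium bromide 5 (not isolated)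
Conditions: Mg turnings, THF, 50 °C; then added to 4, THF, −78 °C; aq NH4Cl
Reagents that add atoms: magnesium, [Mg] (stays only in 5)
Why: Grignard formation followed by 1,2-addition to one squarate carbonyl at low temperature is the standard entry to 4-alkyl-4-hydroxy-2,3-dialkoxycyclobutenones; the new carbinol centre is racemic and is removed in step 3.

Step 3
Reactants: 6 racemic 4-henicosyl-4-hydroxy-2,3-dimethoxycyclobut-2-en-1-one
Product: 7 3-henicosyl-4-methoxycyclobut-3-ene-1,2-dione
Conditions: conc. HCl (cat.), CH2Cl2, rt
Reagents that add atoms: none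
Why: Acid-promoted allylic transposition, in which ionisation of the tertiary hydroxyl gives a methoxy-stabilised cyclobutenyl cation, water returns at the distal methoxy-bearing carbon and the hemiketal loses methanol, the standard conversion of squarate 1,2-adducts into 3-alkyl-4-alkoxycyclobutenediones.

Step 4
Reactants: 8 ethyl prop-1-enyl ether (E/Z mixture)
Product: 10 (Z)-2-bromo-1-ethoxyprop-1-ene, via 1,2-dibromo-1-ethoxypropane 9 (not isolated)
Conditions: Br2, pentane, −78 °C; then PhNEt2, 90 °C; fractional distillation
Reagents that add atoms: bromine, BrBr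
Why: Electrophilic bromine addition to the enol ether gives the α,β-dibromo ether, and amine-mediated dehydrobromination through the oxocarbenium ion removes the bromide next to oxygen and the C2 proton to give the β-bromo enol ether, the isomer with bromine cis to ethoxy being the one needed for a stable lithio species.

Step 5
Reactants: 10 (Z)-2-bromo-1-ethoxyprop-1-ene; 7 3-henicosyl-4-methoxycyclobut-3-ene-1,2-dione
Product: 12 racemic 4-[(Z)-1-ethoxyprop-1-en-2-yl]-2-henicosyl-4-hydroxy-3-methoxycyclobut-2-en-1-one, via 2-lithio-1-ethoxypropene 11 (not isolated)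
Conditions: t-BuLi (2 equiv), THF, −78 °C; then cannulated into 7, THF, −78 °C; aq NH4Cl at −78 °C; Et3N-deactivated SiO2
Reagents that add atoms: t-BuLi, [Li]C(C)(C)C (lithium stays only in 11)
Why: Bromine–lithium exchange with retention gives the oxygen-coordinated β-ethoxyvinyllithium (the second equivalent of t-BuLi destroys t-BuBr), which adds 1,2 to the more electrophilic carbonyl of 7, the one flanked by the methoxy-bearing carbon and not the vinylogous ester carbonyl, as is general for organolithium additions to 3-alkyl-4-alkoxycyclobutenediones; the new quaternary carbinol centre forms as a racemate and is erased in step 6.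

Step 6
Reactants: 12 racemic 4-[(Z)-1-ethoxyprop-1-en-2-yl]-2-henicosyl-4-hydroxy-3-methoxycyclobut-2-en-1-one
Product: 15 2-ethoxy-6-henicosyl-5-methoxy-3-methylbenzene-1,4-diol, via dienylketene 13 (not isolated), via 6-ethoxycyclohexa-2,4-dienone 14 (not isolated)
Conditions: degassed PhMe, 110 °C (p-xylene, 138 °C if slow), Ar, base-washed glassware
Reagents that add atoms: none
Why: Heat causes conrotatory 4π opening of the cyclobutenone bond between the carbonyl carbon and the carbinol carbon; the donor hydroxyl turns outward, so the alkenyl arm of dienylketene 13 lies on the ketene side. The ketene carbon and the ethoxy-bearing alkene terminus then join in a thermally allowed disrotatory 6π electrocyclisation that forms C5–C6 and closes the only ring, the six-membered carbocycle, as dienone 14. The C5–H of 14, alpha to the new carbonyl, is lost by enolisation, which aromatises the ring to hydroquinone 15 with all four oxygens in place. The closest known reaction type is the thermal rearrangement of squarate-derived 4-alkenyl-4-hydroxycyclobutenones to hydroquinones, of which this is a direct case. No stereocentre survives, since the carbinol centre of 12 is erased on ring opening and the C5 centre of 14 on enolisation, so neither needs control. The step needs outward rotation of the hydroxyl and enolisation faster than vinylogous loss of ethanol from 14; the first follows from the donor character of the hydroxyl, the second from the acidity of the C5–H, supported by acid-free solvent and base-washed glass.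

Step 7
Reactants: 15 2-ethoxy-6-henicosyl-5-methoxy-3-methylbenzene-1,4-diol
Product: 16 2-ethoxy-6-henicosyl-5-methoxy-3-methylcyclohexa-2,5-diene-1,4-dione
Conditions: Ag2O, Na2SO4, Et2O, rt (crude 15 used at once)
Reagents that add atoms: none
Why: Two-electron oxidation of an electron-rich hydroquinone to the 1,4-benzoquinone by Ag2O under neutral conditions that leave both vinylogous esters untouched.

Step 8
Reactants: 16 2-ethoxy-6-henicosyl-5-methoxy-3-methylcyclohexa-2,5-diene-1,4-dione
Product: 17 3-henicosyl-2,5-dihydroxy-6-methylcyclohexa-2,5-diene-1,4-dione (target)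
Conditions: 2 M aq NaOH, THF/EtOH, 60 °C; then 2 M HCl
Reagents that add atoms: sodium hydroxide, [Na+].[OH-]
Why: Both alkoxy groups are vinylogous esters on a ring with no free position, so hydroxide replaces them by conjugate addition–elimination to give the dianion of the 2,5-dihydroxyquinone, which acidification protonates, a known hydrolysis of 2,5-dialkoxy-3,6-dialkylbenzoquinones.

**Compound list**

1 | docosanoic acid | CCCCCCCCCCCCCCCCCCCCCC(=O)O | starting material
2 | docosanoyl hypobromite | CCCCCCCCCCCCCCCCCCCCCC(=O)OBr | intermediate (not isolated)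
3 | 1-bromohenicosane | CCCCCCCCCCCCCCCCCCCCCBr | intermediate
4 | dimethyl squarate (3,4-dimethoxycyclobut-3-ene-1,2-dione) | COC1=C(OC)C(=O)C1=O | starting material
5 | henicosylmagnesium bromide | CCCCCCCCCCCCCCCCCCCCC[Mg]Br | intermediate (not isolated)
6 | 4-henicosyl-4-hydroxy-2,3-dimethoxycyclobut-2-en-1-one (racemic) | COC1=C(OC)C(O)(CCCCCCCCCCCCCCCCCCCCC)C1=O | intermediate
7 | 3-henicosyl-4-methoxycyclobut-3-ene-1,2-dione | COC1=C(CCCCCCCCCCCCCCCCCCCCC)C(=O)C1=O | intermediate
8 | ethyl prop-1-enyl ether (E/Z mixture) | CC=COCC | starting material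
9 | 1,2-dibromo-1-ethoxypropane (diastereomer mixture, racemic) | CC(Br)C(Br)OCC | intermediate (not isolated)
10 | (Z)-2-bromo-1-ethoxyprop-1-ene (bromine cis to ethoxy) | C/C(Br)=C/OCC | intermediate
11 | (1-ethoxyprop-1-en-2-yl)lithium, lithium cis to ethoxy | C/C([Li])=C/OCC | intermediate (not isolated)
12 | 4-[(Z)-1-ethoxyprop-1-en-2-yl]-2-henicosyl-4-hydroxy-3-methoxycyclobut-2-en-1-one (racemic) | O=C1C(CCCCCCCCCCCCCCCCCCCCC)=C(OC)C1(O)/C(C)=C\OCC | intermediate
13 | (3Z,5Z)-6-ethoxy-2-henicosyl-4-hydroxy-3-methoxy-5-methylhexa-1,3,5-trien-1-one (dienylketene) | O=C=C(CCCCCCCCCCCCCCCCCCCCC)/C(OC)=C(O)\C(C)=C/OCC | intermediate (not isolated)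
14 | 6-ethoxy-2-henicosyl-4-hydroxy-3-methoxy-5-methylcyclohexa-2,4-dien-1-one (racemic) | O=C1C(CCCCCCCCCCCCCCCCCCCCC)=C(OC)C(O)=C(C)C1OCC | intermediate (not isolated)
15 | 2-ethoxy-6-henicosyl-5-methoxy-3-methylbenzene-1,4-diol | Oc1c(CCCCCCCCCCCCCCCCCCCCC)c(OC)c(O)c(C)c1OCC | intermediate
16 | 2-ethoxy-6-henicosyl-5-methoxy-3-methylcyclohexa-2,5-diene-1,4-dione | O=C1C(CCCCCCCCCCCCCCCCCCCCC)=C(OC)C(=O)C(C)=C1OCC | intermediate
17 | 3-henicosyl-2,5-dihydroxy-6-methylcyclohexa-2,5-diene-1,4-dione | CCCCCCCCCCCCCCCCCCCCCC1=C(O)C(=O)C(C)=C(O)C1=O | target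

**Step count**

Total steps: 8. Longest linear sequence: 7 steps (steps 1, 2, 3, 5, 6, 7, 8, from docosanoic acid).

**Steps most likely to fail**

Step 5. The bromine–lithium exchange may be overtaken by loss of LiOEt from 11. The nucleophile may add twice or at the vinylogous ester carbonyl. The β-ethoxyvinyl carbinol may also ionise and collapse to an enal on acidic contact during isolation. The fallback sets out from 7 and rejoins the route at 17. Commercial isopropenylmagnesium bromide is added to 7 (THF, −78 °C) to give racemic 2-henicosyl-4-hydroxy-3-methoxy-4-(prop-1-en-2-yl)cyclobut-2-en-1-one F1, which has no labile enol ether. The same thermal ring expansion (p-xylene, reflux) should give 2-henicosyl-3-methoxy-5-methylbenzene-1,4-diol F2, and Ag2O oxidation should give 2-henicosyl-3-methoxy-5-methylcyclohexa-2,5-diene-1,4-dione F3. The missing C5 oxygen is then added. Nucleophilic epoxidation (H2O2, Na2CO3, aqueous dioxane) at the only unsubstituted quinone carbon should give racemic 4-henicosyl-3-methoxy-1-methyl-7-oxabicyclo[4.1.0]hept-3-ene-2,5-dione F4. Acid (concentrated H2SO4, 0 °C) should isomerise the epoxide, a known conversion of quinone epoxides into hydroxyquinones, to 2-henicosyl-6-hydroxy-3-methoxy-5-methylcyclohexa-2,5-diene-1,4-dione F5. Hydrolysis under the conditions of step 8 then gives 17.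

Step 6. Vinylogous expulsion of ethanol from dienone 14 may outrun enolisation, which would remove the C5 oxygen. The free hydroxyl may capture the ketene if part of the material opens with the hydroxyl turned inward. Traces of acid may hydrolyse the enol ether before ring opening. The fallback sets out from 12 and rejoins at 16. The carbinol is capped (TMSCl, Et3N, DMAP cat., CH2Cl2, 0 °C) to give racemic 4-[(Z)-1-ethoxyprop-1-en-2-yl]-2-henicosyl-3-methoxy-4-[(trimethylsilyl)oxy]cyclobut-2-en-1-one F6. Thermolysis in p-xylene should then end at 2-ethoxy-6-henicosyl-5-methoxy-3-methyl-4-[(trimethylsilyl)oxy]phenol F7. With the oxygen capped there is no hydroxyl to trap the ketene and no enol push behind ethoxide loss. Oxidative desilylation with (NH4)2Ce(NO3)6 in aqueous MeCN at 0 °C gives 16.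

Step 4. Dehydrobromination through the oxocarbenium ion may proceed with poor control of alkene geometry, and only the isomer with bromine cis to ethoxy leads to a lithio species that does not eliminate LiOEt. Hydrolysis of the α-bromo ether by adventitious water is a second loss channel. The fallback does not start from a numbered compound: it sets out from commercial 1-ethoxyprop-1-yne F8, in place of 8 and 10, and rejoins at 11. Radical hydrostannation (Bu3SnH, AIBN, 70 °C, neat) is expected to place tin on the methyl-bearing alkyne carbon, remote from oxygen, and to deliver hydrogen anti. This gives (Z)-tributyl(1-ethoxyprop-1-en-2-yl)stannane F9 with tin cis to ethoxy. Tin–lithium exchange with n-BuLi (THF, −78 °C) proceeds with retention to 11, which is used as in step 5.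

**Further compounds**

F1 | step 5 | 2-henicosyl-4-hydroxy-3-methoxy-4-(prop-1-en-2-yl)cyclobut-2-en-1-one (racemic) | O=C1C(CCCCCCCCCCCCCCCCCCCCC)=C(OC)C1(O)C(C)=C
F2 | step 5 | 2-henicosyl-3-methoxy-5-methylbenzene-1,4-diol | Oc1cc(C)c(O)c(OC)c1CCCCCCCCCCCCCCCCCCCCC
F3 | step 5 | 2-henicosyl-3-methoxy-5-methylcyclohexa-2,5-diene-1,4-dione | O=C1C=C(C)C(=O)C(OC)=C1CCCCCCCCCCCCCCCCCCCCC
F4 | step 5 | 4-henicosyl-3-methoxy-1-methyl-7-oxabicyclo[4.1.0]hept-3-ene-2,5-dione (racemic) | O=C1C(CCCCCCCCCCCCCCCCCCCCC)=C(OC)C(=O)C2(C)OC12
F5 | step 5 | 2-henicosyl-6-hydroxy-3-methoxy-5-methylcyclohexa-2,5-diene-1,4-dione | O=C1C(CCCCCCCCCCCCCCCCCCCCC)=C(OC)C(=O)C(C)=C1O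
F6 | step 6 | 4-[(Z)-1-ethoxyprop-1-en-2-yl]-2-henicosyl-3-methoxy-4-[(trimethylsilyl)oxy]cyclobut-2-en-1-one (racemic) | O=C1C(CCCCCCCCCCCCCCCCCCCCC)=C(OC)C1(O[Si](C)(C)C)/C(C)=C\OCC
F7 | step 6 | 2-ethoxy-6-henicosyl-5-methoxy-3-methyl-4-[(trimethylsilyl)oxy]phenol | Oc1c(CCCCCCCCCCCCCCCCCCCCC)c(OC)c(O[Si](C)(C)C)c(C)c1OCC
F8 | step 4 | 1-ethoxyprop-1-yne | CC#COCC
F9 | step 4 | (Z)-tributyl(1-ethoxyprop-1-en-2-yl)stannane | CCCC[Sn](CCCC)(CCCC)/C(C)=C\OCC
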